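## Retrosynthetic overview

1. Target ⇒ colupulone: open the pyran O1–C2 bond and return two hydrogens. Forward, one of the two enantiotopic geminal prenyl groups closes onto the C5 enol oxygen in an enantiotopic-group-selective oxidative (Wacker-type) cyclisation. This is the biosynthetic ring closure, and it creates the only stereocentre.
2. Colupulone ⇒ phloroisobutyrophenone + three prenyl units: two aromatic C-prenylations, then alkylative dearomatisation, in one flask, as in β-acid biosynthesis.
3. Phloroisobutyrophenone ⇒ phloroglucinol + an isobutyryl unit (Friedel–Crafts acylation, standing in for the polyketide step).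
4. Ring order: the carbocycle is the phloroglucinol ring of the starting material, dearomatised in the second step; the pyran ring is formed last.

Assumption: all β-triketones are drawn in the tautomer of the target SMILES, in which the stereocentre is 4aR; the sense of induction of the new step 3 cannot be predicted, so the route is written for the ligand enantiomer that gives 4aR.

## Route

Step 1
Reactants: 1 phloroglucinol (benzene-1,3,5-triol); 2 isobutyryl chloride (2-methylpropanoyl chloride)
Product: 3 phloroisobutyrophenone [2-methyl-1-(2,4,6-trihydroxyphenyl)propan-1-one]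
Conditions: AlCl3 (3.5 equiv), PhNO2/CH2Cl2, 0 °C to 45 °C; then ice/aq HCl
Reagents that add atoms: isobutyryl chloride (2), CC(C)C(Cl)=O
Why: Friedel–Crafts C-acylation of the strongly activated, threefold-symmetric ring, where the hydrogen-bonded aryl ketone product is deactivated so the reaction stops at mono-acylation; no stereocentre.

Step 2
Reactants: 3 phloroisobutyrophenone; 4 prenyl bromide (1-bromo-3-methylbut-2-ene)
Product: 7 colupulone [3,5-dihydroxy-4,6,6-tris(3-methylbut-2-en-1-yl)-2-(2-methylpropanoyl)cyclohexa-2,4-dien-1-one; achiral], via monoprenyl phloroisobutyrophenone 5 (not isolated), via deoxycohumulone 6 (not isolated)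
Conditions: prenyl bromide (3.1 equiv), 10% aq KOH, 0 °C, Ar; then aq HCl to pH 2
Reagents that add atoms: prenyl bromide (4), CC(C)=CCBr
Why: In protic base the phloroglucinolate alkylates at carbon: two aromatic C-prenylations, then alkylative dearomatisation at a prenyl-bearing carbon (the classical lupulone synthesis) give the geminal diprenyl β-triketone; no stereocentre, since C6 carries two identical prenyl groups and is prochiral.

Step 3
Reactants: 7 colupulone
Product: 8 target, (4aR)-7-hydroxy-2,2-dimethyl-4a,8-bis(3-methylbut-2-en-1-yl)-6-(2-methylpropanoyl)-2H-chromen-5(4aH)-one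
Conditions: Pd(OCOCF3)2 (10 mol%), i-Pr-SPRIX (spiro bis(isoxazoline) ligand, 15 mol%, the enantiomer that delivers (4aR)-8), p-benzoquinone (1.3 equiv), CH2Cl2, 0 °C to 25 °C, Ar, dark; stopped at about 80% conversion
Reagents that add atoms: none
Why: Proposed new method: desymmetrising oxidative oxa-Wacker cyclisation in which the free C5 enol oxygen (the other ring oxygens are tied up in the hydrogen-bonded β-triketone) adds 6-endo (Markovnikov) to one of the two enantiotopic C6 prenyl alkenes on the chiral cationic divalent palladium centre; the secondary alkylpalladium can β-hydride-eliminate only towards the former CH2 (its other neighbour is the quaternary O–CMe2 carbon), which gives the 3,4-alkene, and benzoquinone reoxidises zerovalent palladium; because the nucleophilic oxygen lies in the mirror plane of 7, the ligand has only to tell the prenyl above the ring from the one below, and closure of the pro-R prenyl gives 4aR; the closest known reaction types are the enantioselective 6-endo-trig Wacker-type cyclisation of 2-geranylphenols to 2H-chromenes with this catalyst system, desymmetrising Wacker cyclisations of dialkenyl alcohols with palladium–SPRIX, and the oxidative alkoxylation of α-alkenyl β-diketones through the enol oxygen with divalent palladium.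

## Compound list

1 | phloroglucinol (benzene-1,3,5-triol) | Oc1cc(O)cc(O)c1 | starting material
2 | isobutyryl chloride (2-methylpropanoyl chloride) | CC(C)C(Cl)=O | starting material
3 | phloroisobutyrophenone, 2-methyl-1-(2,4,6-trihydroxyphenyl)propan-1-one | CC(C)C(=O)c1c(O)cc(O)cc1O | intermediate
4 | prenyl bromide (1-bromo-3-methylbut-2-ene) | CC(C)=CCBr | starting material
5 | monoprenyl phloroisobutyrophenone, 2-methyl-1-[2,4,6-trihydroxy-3-(3-methylbut-2-en-1-yl)phenyl]propan-1-one | CC(C)C(=O)c1c(O)cc(O)c(CC=C(C)C)c1O | intermediate
6 | deoxycohumulone, 2-methyl-1-[2,4,6-trihydroxy-3,5-bis(3-methylbut-2-en-1-yl)phenyl]propan-1-one | CC(C)C(=O)c1c(O)c(CC=C(C)C)c(O)c(CC=C(C)C)c1O | intermediate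
7 | colupulone, 3,5-dihydroxy-4,6,6-tris(3-methylbut-2-en-1-yl)-2-(2-methylpropanoyl)cyclohexa-2,4-dien-1-one (achiral) | CC(C)C(=O)C1=C(O)C(CC=C(C)C)=C(O)C(CC=C(C)C)(CC=C(C)C)C1=O | intermediate
8 | (4aR)-7-hydroxy-2,2-dimethyl-4a,8-bis(3-methylbut-2-en-1-yl)-6-(2-methylpropanoyl)-2H-chromen-5(4aH)-one | CC(C)=CCC1=C2OC(C)(C)C=C[C@@]2(CC=C(C)C)C(=O)C(C(=O)C(C)C)=C1O | target

## Step count and risks

Total step count: 3. Longest linear sequence: 3 steps (1 → 3 → 7 → 8).

Steps most likely to fail, in order of risk:

Step 3 is the riskiest. The C4 prenyl can close onto the same oxygen and would give an achiral 8,8-diprenyl chromenone isomer. Only the 2:1 statistical factor and the gem-dialkyl effect favour the C6 prenyls. Closure onto the C1 oxygen would give the other ring-fused isomer. The β-triketone may also hold the palladium as a chelate, the enantiotopic-group selection is untested, and the product can cyclise a second time. The fallback sets out from 7 and comes back at 8. It replaces metal activation by an organocatalytic desymmetrising bromoetherification: N-bromosuccinimide (O=C1CCC(=O)N1Br, 1.05 equiv) and a cinchona-derived amino-thiocarbamate catalyst (10 mol%) in CHCl3/toluene at −50 °C. The quinuclidine nitrogen pairs with the acidic C5 hydroxyl and the thiocarbamate sulfur hands the bromonium to the prenyl on one face. The closest precedents are enantioselective bromocyclisation of olefinic 1,3-dicarbonyl compounds through the enol oxygen and desymmetrising bromolactonisation of α,α-diallyl acids. The 6-endo anti addition gives the bromide (3S,4aR)-3-bromo-7-hydroxy-2,2-dimethyl-4a,8-bis(3-methylbut-2-en-1-yl)-6-(2-methylpropanoyl)-3,4-dihydro-2H-chromen-5(4aH)-one F1, drawn as the 3,4a-trans isomer expected from a chair-like closure. Its C3 configuration is then erased by anti-E2 elimination with DBU (3 equiv) in toluene at 80 °C, which can only take a C4 hydrogen and so delivers 8.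

Step 2 is next. Over-alkylation to the tetraprenyl compound, O-prenylation and air oxidation of the β-acid keep the one-flask yield modest (about 30–40% is typical of this kind of triple prenylation). The fallback sets out from 3 and comes back at 7. It separates the two kinds of C–C bond formation and changes the first to an acid-mediated Friedel–Crafts prenylation. Compound 3 is treated with 2-methylbut-3-en-2-ol (CC(C)(O)C=C, 2.2 equiv) and BF3·OEt2 in dioxane at 25 °C, and deoxycohumulone 6 is isolated. Compound 6 is then dearomatised with one equivalent of 4 and NaOMe in MeOH at 0 °C to give 7. This fallback makes no compound outside the list (F0).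

Step 1 is the least risky. Possible problems are O-acylation or diacylation, incompletely dried phloroglucinol and tedious removal of nitrobenzene. The fallback sets out from 1 and comes back at 3. It is a Houben–Hoesch reaction: isobutyronitrile (CC(C)C#N), ZnCl2 and HCl gas in Et2O at 0 °C precipitate the ketiminium salt 2-methyl-1-(2,4,6-trihydroxyphenyl)propan-1-iminium chloride F2. This cannot acylate twice, and boiling water hydrolyses it to 3.

## Further compounds

F1 | step 3 | (3S,4aR)-3-bromo-7-hydroxy-2,2-dimethyl-4a,8-bis(3-methylbut-2-en-1-yl)-6-(2-methylpropanoyl)-3,4-dihydro-2H-chromen-5(4aH)-one | CC(C)=CCC1=C2OC(C)(C)[C@@H](Br)C[C@@]2(CC=C(C)C)C(=O)C(C(=O)C(C)C)=C1O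
F0 | step 2 | none | none
F2 | step 1 | 2-methyl-1-(2,4,6-trihydroxyphenyl)propan-1-iminium chloride | CC(C)C(=[NH2+])c1c(O)cc(O)cc1O.[Cl-]
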